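**Plan**

- Target in eudesmane numbering: methyl 3β-angeloyloxy-5α-hydroperoxyeudesma-4(15),11(13)-dien-12-oate, (3S,5S,7R,10S). Retrosynthetic cuts in order: O–C5 with the C4=C15 shift (singlet-oxygen ene), the C3–O ester bond (Mitsunobu), C11–C12 (carbonylation of an enol triflate), then C5–C10 and C3–C4 together (nickel-catalysed dienyne [4+2]), C1–C2 (Stille) and C6–C7 (auxiliary alkylation).
- Enabling feature: ring A is a cyclohexene whose C4=C5 alkene carries C15 on C4 and lies between oxygenated C3 and quaternary C10. That is a but-2-ynyl unit (C15–C4≡C5–C6) added across a 1-silyloxy-4-methyl diene (C3=C2–C1=C10).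
- Forward: hex-5-yn-1-ol gives the C7–C10 chain as an E-vinyl iodide acid; imide alkylation adds C6–C5≡C4–C15; Stille coupling adds C2–C3 as an E-silyl enol ether; the cycloaddition closes rings A and B in one step; the acrylate, the angelate and the hydroperoxide follow.
- Stereochemistry: C7 from the (S)-benzyloxazolidinone; C10 from C7 through a chair-like tether in the cycloaddition; C3 from the E enol ether (suprafacial addition gives 3α), inverted to 3β in the Mitsunobu step; C5 from α-face attack of singlet oxygen.
- Alkene geometry: C10=C1 from syn-carboalumination; C2=C3 from a stereoretentive alkenyllithium oxygenation and Stille coupling (direct enolization of the corresponding β,γ-unsaturated aldehyde would not secure the E enol ether); the angelate from angelic acid.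

Key step: step 8

Remark: eudesmane numbering is used for all bicyclic compounds (C14 on C10, C15 on C4, C11 on C7, C12 the ester carbon, C13 the methylene; 7β side chain and 10β-methyl throughout); species that exist only bound to a catalyst are described in the Why lines and carry no number.

Step 1
Reactants: 1 hex-5-yn-1-ol
Product: 3 (E)-6-iodo-5-methylhex-5-en-1-ol, via alkenylalane 2 (not isolated)
Conditions: Me3Al (3 equiv), Cp2ZrCl2 (0.25 equiv), CH2Cl2, 0 °C to rt; then I2, THF, −30 to 0 °C
Reagents that add atoms: trimethylaluminium, C[Al](C)C; iodine, II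
Why: Zirconium-catalysed methylalumination of the terminal alkyne (Negishi carboalumination) adds methyl and aluminium syn with methyl on the internal carbon, and iodinolysis of the C–Al bond with retention fixes the E geometry of the future C10=C1 alkene.

Step 2
Reactants: 3 (E)-6-iodo-5-methylhex-5-en-1-ol
Product: 5 (E)-6-iodo-5-methylhex-5-enoic acid, via aldehyde 4 (not isolated)
Conditions: TEMPO (cat.), PhI(OAc)2 (2.2 equiv), MeCN/H2O 1:1, rt
Reagents that add atoms: water, O
Why: The oxoammonium species from TEMPO oxidizes the primary alcohol to the aldehyde and, through its hydrate, on to the acid (TEMPO/PhI(OAc)2 oxidation), and should leave the vinyl iodide and the trisubstituted alkene untouched.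

Step 3
Reactants: 5 (E)-6-iodo-5-methylhex-5-enoic acid; 6 (S)-4-benzyloxazolidin-2-one
Product: 8 (4S)-4-benzyl-3-[(5E)-6-iodo-5-methylhex-5-enoyl]-1,3-oxazolidin-2-one, via mixed anhydride 7 (not isolated)
Conditions: PivCl, Et3N, THF, −20 °C; then 6, LiCl, −20 °C to rt
Reagents that add atoms: none
Why: N-acylation of the oxazolidinone through the mixed pivalic anhydride with LiCl/Et3N activation is the standard mild entry to Evans imides and creates no stereocentre.

Step 4
Reactants: 8 (4S)-4-benzyl-3-[(5E)-6-iodo-5-methylhex-5-enoyl]-1,3-oxazolidin-2-one; 9 1-bromobut-2-yne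
Product: 11 (4S)-4-benzyl-3-[(2R,5E)-2-(but-2-yn-1-yl)-6-iodo-5-methylhex-5-enoyl]-1,3-oxazolidin-2-one, via sodium enolate 10 (not isolated)
Conditions: NaN(SiMe3)2, THF, −78 °C; then 9, −78 to −45 °C
Reagents that add atoms: none
Why: Evans asymmetric alkylation: the chelated Z-sodium enolate is attacked by the propargylic bromide on the face away from the benzyl group, which sets C7 as R (the 7β side chain of the target), and the vinyl iodide should be inert to the amide base at −78 °C.

Step 5
Reactants: 11 (4S)-4-benzyl-3-[(2R,5E)-2-(but-2-yn-1-yl)-6-iodo-5-methylhex-5-enoyl]-1,3-oxazolidin-2-one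
Product: 12 methyl (2R,5E)-2-(but-2-yn-1-yl)-6-iodo-5-methylhex-5-enoate
Conditions: MeOMgBr (from MeMgBr and MeOH), MeOH/CH2Cl2, 0 °C to rt
Reagents that add atoms: bromomagnesium methoxide, CO[Mg]Br
Why: Transesterification of the exocyclic imide carbonyl with bromomagnesium methoxide releases the auxiliary without enolizing the α-branched centre, so C7 should be kept.

Step 6
Reactants: 13 (E)-1,2-bis(tributylstannyl)ethene
Product: 16 (E)-tributyl[2-(tert-butyldimethylsilyloxy)ethenyl]stannane, via stannylvinyllithium 14 (not isolated), via lithium enolate 15 (not isolated)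
Conditions: n-BuLi (1.0 equiv), THF, −78 °C; then t-BuOOLi (from t-BuOOH and n-BuLi), THF, −78 to −20 °C; then TBSCl, DMPU, −78 °C to rt
Reagents that add atoms: lithium tert-butyl peroxide, CC(C)(C)OO[Li]; tert-butyldimethylsilyl chloride, CC(C)(C)[Si](C)(C)Cl
Why: Tin–lithium exchange gives the E-alkenyllithium with retention, electrophilic oxygenation of the C–Li bond by the lithium alkyl peroxide (oxidation of alkenyllithiums to enolates) also retains configuration, and O-silylation of the aldehyde enolate should then deliver the E-configured β-stannyl silyl enol ether.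

Step 7
Reactants: 12 methyl (2R,5E)-2-(but-2-yn-1-yl)-6-iodo-5-methylhex-5-enoate; 16 (E)-tributyl[2-(tert-butyldimethylsilyloxy)ethenyl]stannane
Product: 17 methyl (2R,5E,7E)-2-(but-2-yn-1-yl)-8-(tert-butyldimethylsilyloxy)-5-methylocta-5,7-dienoate
Conditions: Pd2(dba)3 (2.5 mol %), AsPh3 (20 mol %), NMP, rt to 40 °C, dark
Reagents that add atoms: none
Why: Stille coupling (oxidative addition of the vinyl iodide to zerovalent palladium, tin-to-palladium transmetallation, reductive elimination) joins the two sp2 carbons with retention at both under neutral, fluoride-free conditions, so the (5E,7E)-silyloxy diene should form with the ester, the alkyne and the silyl enol ether intact.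

Step 8
Reactants: 17 methyl (2R,5E,7E)-2-(but-2-yn-1-yl)-8-(tert-butyldimethylsilyloxy)-5-methylocta-5,7-dienoate
Product: 18 methyl 3α-(tert-butyldimethylsilyloxy)-12,13-dinoreudesma-1,4-dien-11-oate
Conditions: Ni(cod)2 (15 mol %), P[OCH(CF3)2]3 (45 mol %), cyclohexane, 25 to 80 °C
Reagents that add atoms: none
Why: Zerovalent nickel binds the C4≡C5 alkyne and the C10=C1–C2=C3 diene, oxidative cyclization joins C5 to C10 to give a σ-vinyl/η3-allyl nickelacycle, and reductive elimination closes C3–C4 and frees the cyclohexa-1,4-diene, a union that the unactivated partners would not undergo thermally. The closest known reaction type is the nickel–phosphite-catalysed intramolecular [4+2] cycloaddition of dienynes, which accepts silyl ethers, esters and methyl-substituted alkynes and has been shown to form ring-fusion quaternary carbons. Ring B closes in the oxidative cyclization, the alkyne carbon C5 reaching the diene terminus C10 through the four-atom C6–C9 tether, and ring A is the six-membered ring of the cycloaddition itself, completed by the C3–C4 reductive elimination. C10 is controlled by C7: the tether folds chair-like with the ester equatorial, and the diene then presents the face that puts the C10 methyl axial and cis to the ester (10β-methyl with 7β-ester). C3 is controlled by the diene geometry: addition is suprafacial on the (5E,7E)-diene, so the outside silyloxy group ends cis to C9 and trans to the angular methyl (3α), the configuration that the later inversion needs. The step needs [4+2] periselectivity over alkyne oligomerization and the facial selectivity just described; the tether, the absence of any terminal alkyne and the electron-poor phosphite should secure the first, and the equatorial preference of the C7 ester the second.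

Step 9
Reactants: 18 methyl 3α-(tert-butyldimethylsilyloxy)-12,13-dinoreudesma-1,4-dien-11-oate
Product: 19 methyl 3α-(tert-butyldimethylsilyloxy)-12,13-dinoreudesm-4-en-11-oate
Conditions: H2 (1–4 atm), RhCl(PPh3)3 (10 mol %), benzene/EtOH, rt
Reagents that add atoms: none
Why: Homogeneous hydrogenation with RhCl(PPh3)3 discriminates alkenes by substitution, so the cis-disubstituted C1=C2 bond should be saturated while the tetrasubstituted C4=C5 bond and the allylic silyl ether stay intact; no stereocentre is formed.

Step 10
Reactants: 19 methyl 3α-(tert-butyldimethylsilyloxy)-12,13-dinoreudesm-4-en-11-oate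
Product: 21 3α-(tert-butyldimethylsilyloxy)-12-noreudesm-4-en-11-one, via Weinreb amide 20 (not isolated)
Conditions: MeNHOMe·HCl, i-PrMgCl, THF, −20 to 0 °C; then MeMgBr, 0 °C to rt; aq. NH4Cl
Reagents that add atoms: methylmagnesium bromide, C[Mg]Br
Why: The ester is converted in one flask into the Weinreb amide (aminolysis by the magnesium amide) and then into the methyl ketone by Grignard addition, the chelated tetrahedral intermediate preventing over-addition, while C7 already holds its equatorial, thermodynamically preferred configuration.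

Step 11
Reactants: 21 3α-(tert-butyldimethylsilyloxy)-12-noreudesm-4-en-11-one
Product: 23 3α-(tert-butyldimethylsilyloxy)-12-noreudesma-4,11(13)-dien-11-yl trifluoromethanesulfonate, via potassium enolate 22 (not isolated)
Conditions: KN(SiMe3)2, THF, −78 °C; then PhNTf2, −78 to 0 °C
Reagents that add atoms: N-phenylbis(trifluoromethanesulfonimide), O=S(=O)(C(F)(F)F)N(c1ccccc1)S(=O)(=O)C(F)(F)F
Why: Kinetic deprotonation with the bulky potassium amide should occur at the methyl group and not at the hindered C7 methine, and O-sulfonylation of the terminal enolate gives the 1,1-disubstituted enol triflate (enol triflate formation).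

Step 12
Reactants: 23 3α-(tert-butyldimethylsilyloxy)-12-noreudesma-4,11(13)-dien-11-yl trifluoromethanesulfonate
Product: 24 methyl 3α-(tert-butyldimethylsilyloxy)eudesma-4,11(13)-dien-12-oate
Conditions: Pd(OAc)2 (5 mol %), PPh3 (10 mol %), Et3N, CO (1 atm), MeOH/DMF, 40 °C
Reagents that add atoms: carbon monoxide, [C-]#[O+]; methanol, CO
Why: Palladium-catalysed methoxycarbonylation of the enol triflate (oxidative addition, CO insertion, methanolysis) turns C11 into the α-methylene ester, the standard passage from a methyl ketone to a 2-substituted acrylate.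

Step 13
Reactants: 24 methyl 3α-(tert-butyldimethylsilyloxy)eudesma-4,11(13)-dien-12-oate
Product: 25 methyl 3α-hydroxyeudesma-4,11(13)-dien-12-oate
Conditions: HF·pyridine, pyridine/THF, 0 °C to rt
Reagents that add atoms: none
Why: Fluoride cleavage of the silyl ether with buffered HF·pyridine should unmask the 3α-alcohol without a base that could add to the acrylate and without touching C3.

Step 14
Reactants: 25 methyl 3α-hydroxyeudesma-4,11(13)-dien-12-oate; 26 angelic acid
Product: 28 methyl 3β-[(Z)-2-methylbut-2-enoyloxy]eudesma-4,11(13)-dien-12-oate, via alkoxyphosphonium angelate 27 (not isolated)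
Conditions: PPh3, DIAD, toluene, 0 °C to rt
Reagents that add atoms: none
Why: Mitsunobu esterification: the carboxylate displaces the alkoxyphosphonium group at C3 by SN2 with inversion, turning the pseudoaxial 3α-alcohol into the 3β-angelate, and because angelic acid acts only as a nucleophile its Z geometry is not endangered, while SN2′ attack would have to occur at fully substituted C5.

Step 15
Reactants: 28 methyl 3β-[(Z)-2-methylbut-2-enoyloxy]eudesma-4,11(13)-dien-12-oate
Product: 29 methyl 3β-[(Z)-2-methylbut-2-enoyloxy]-5α-hydroperoxyeudesma-4(15),11(13)-dien-12-oate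
Conditions: O2, visible light, tetraphenylporphyrin (cat.), CH2Cl2, −20 °C
Reagents that add atoms: dioxygen, O=O
Why: Schenck ene reaction: singlet oxygen should react only with the electron-rich tetrasubstituted C4=C5 bond, bond to C5 from the α face opposite the axial C14 methyl and the 3β-ester, and take hydrogen from C15 (the alkyl group geminal to the oxygenated allylic carbon), which moves the alkene to C4=C15 and gives the 5α-hydroperoxide, the acrylate and the angelate being too electron-poor to compete.

**Compound list**

1 | hex-5-yn-1-ol | C#CCCCCO | starting material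
2 | dimethyl[(E)-6-(dimethylalumanyloxy)-2-methylhex-1-en-1-yl]alane (alkenylalane, not isolated) | C[Al](C)OCCCC/C(C)=C/[Al](C)C | intermediate
3 | (E)-6-iodo-5-methylhex-5-en-1-ol | OCCCC/C(C)=C/I | intermediate
4 | (E)-6-iodo-5-methylhex-5-enal (not isolated) | O=CCCC/C(C)=C/I | intermediate
5 | (E)-6-iodo-5-methylhex-5-enoic acid | OC(=O)CCC/C(C)=C/I | intermediate
6 | (S)-4-benzyloxazolidin-2-one | O=C1N[C@@H](Cc2ccccc2)CO1 | starting material
7 | (E)-6-iodo-5-methylhex-5-enoic pivalic anhydride (not isolated) | CC(C)(C)C(=O)OC(=O)CCC/C(C)=C/I | intermediate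
8 | (4S)-4-benzyl-3-[(5E)-6-iodo-5-methylhex-5-enoyl]-1,3-oxazolidin-2-one | O=C(CCC/C(C)=C/I)N1[C@@H](Cc2ccccc2)COC1=O | intermediate
9 | 1-bromobut-2-yne | CC#CCBr | starting material
10 | sodium Z-enolate of imide 8 (not isolated) | [Na+].[O-]/C(=C\CC/C(C)=C/I)N1[C@@H](Cc2ccccc2)COC1=O | intermediate
11 | (4S)-4-benzyl-3-[(2R,5E)-2-(but-2-yn-1-yl)-6-iodo-5-methylhex-5-enoyl]-1,3-oxazolidin-2-one | CC#CC[C@H](C(=O)N1[C@@H](Cc2ccccc2)COC1=O)CC/C(C)=C/I | intermediate
12 | methyl (2R,5E)-2-(but-2-yn-1-yl)-6-iodo-5-methylhex-5-enoate | CC#CC[C@H](C(=O)OC)CC/C(C)=C/I | intermediate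
13 | (E)-1,2-bis(tributylstannyl)ethene | CCCC[Sn](CCCC)(CCCC)/C=C/[Sn](CCCC)(CCCC)CCCC | starting material
14 | (E)-2-(tributylstannyl)ethenyllithium (not isolated) | [Li]/C=C/[Sn](CCCC)(CCCC)CCCC | intermediate
15 | lithium (E)-2-(tributylstannyl)ethenolate (not isolated) | [Li]O/C=C/[Sn](CCCC)(CCCC)CCCC | intermediate
16 | (E)-tributyl[2-(tert-butyldimethylsilyloxy)ethenyl]stannane | CC(C)(C)[Si](C)(C)O/C=C/[Sn](CCCC)(CCCC)CCCC | intermediate
17 | methyl (2R,5E,7E)-2-(but-2-yn-1-yl)-8-(tert-butyldimethylsilyloxy)-5-methylocta-5,7-dienoate | CC#CC[C@H](C(=O)OC)CC/C(C)=C/C=C/O[Si](C)(C)C(C)(C)C | intermediate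
18 | methyl 3α-(tert-butyldimethylsilyloxy)-12,13-dinoreudesma-1,4-dien-11-oate (7β-CO2Me, 10β-CH3) | COC(=O)[C@@H]1CC[C@@]2(C)C=C[C@@H](O[Si](C)(C)C(C)(C)C)C(C)=C2C1 | intermediate
19 | methyl 3α-(tert-butyldimethylsilyloxy)-12,13-dinoreudesm-4-en-11-oate | COC(=O)[C@@H]1CC[C@@]2(C)CC[C@@H](O[Si](C)(C)C(C)(C)C)C(C)=C2C1 | intermediate
20 | N-methoxy-N-methyl-3α-(tert-butyldimethylsilyloxy)-12,13-dinoreudesm-4-en-11-amide (Weinreb amide, not isolated) | CON(C)C(=O)[C@@H]1CC[C@@]2(C)CC[C@@H](O[Si](C)(C)C(C)(C)C)C(C)=C2C1 | intermediate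
21 | 3α-(tert-butyldimethylsilyloxy)-12-noreudesm-4-en-11-one (7β-acetyl) | CC(=O)[C@@H]1CC[C@@]2(C)CC[C@@H](O[Si](C)(C)C(C)(C)C)C(C)=C2C1 | intermediate
22 | potassium enolate of 21 at the methyl group (not isolated) | [K+].[O-]C(=C)[C@@H]1CC[C@@]2(C)CC[C@@H](O[Si](C)(C)C(C)(C)C)C(C)=C2C1 | intermediate
23 | 3α-(tert-butyldimethylsilyloxy)-12-noreudesma-4,11(13)-dien-11-yl trifluoromethanesulfonate | C=C(OS(=O)(=O)C(F)(F)F)[C@@H]1CC[C@@]2(C)CC[C@@H](O[Si](C)(C)C(C)(C)C)C(C)=C2C1 | intermediate
24 | methyl 3α-(tert-butyldimethylsilyloxy)eudesma-4,11(13)-dien-12-oate | C=C(C(=O)OC)[C@@H]1CC[C@@]2(C)CC[C@@H](O[Si](C)(C)C(C)(C)C)C(C)=C2C1 | intermediate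
25 | methyl 3α-hydroxyeudesma-4,11(13)-dien-12-oate | C=C(C(=O)OC)[C@@H]1CC[C@@]2(C)CC[C@@H](O)C(C)=C2C1 | intermediate
26 | angelic acid, (Z)-2-methylbut-2-enoic acid | C/C=C(/C)C(=O)O | starting material
27 | 3α-(triphenylphosphoniooxy) derivative of 25 as its angelate salt (not isolated) | C=C(C(=O)OC)[C@@H]1CC[C@@]2(C)CC[C@@H](O[P+](c3ccccc3)(c3ccccc3)c3ccccc3)C(C)=C2C1.C/C=C(/C)C(=O)[O-] | intermediate
28 | methyl 3β-[(Z)-2-methylbut-2-enoyloxy]eudesma-4,11(13)-dien-12-oate | C=C(C(=O)OC)[C@@H]1CC[C@@]2(C)CC[C@H](OC(=O)/C(C)=C\C)C(C)=C2C1 | intermediate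
29 | methyl (3S,5S,7R,10S)-3β-[(Z)-2-methylbut-2-enoyloxy]-5α-hydroperoxyeudesma-4(15),11(13)-dien-12-oate | C=C(C(=O)OC)[C@@H]1CC[C@@]2(C)CC[C@H](OC(=O)/C(C)=C\C)C(=C)[C@]2(OO)C1 | target

**Count and risks**

Total steps: 15. Longest linear sequence: 14 steps (steps 1–5 and 7–15, from hex-5-yn-1-ol); step 6 prepares stannane 16 in one step from commercial 13.

The three steps most likely to fail:

Step 8. The facial selectivity may be poor, because the equatorial preference of an ester is small and the C7 centre may transmit too little bias to C10; the hindered diene (inside methyl, quaternary centre formed) may also react slowly. Fallback: carry C11 through the cycloaddition as a quaternary ketal carbon, which can only sit equatorial. From 12, aminolysis with MeNHOMe·HCl/i-PrMgCl gives the Weinreb amide F1 and MeMgBr then the methyl ketone F2. Ketalization with 1,2-bis(trimethylsilyloxy)ethane and catalytic TMSOTf at −78 °C, cold enough to avoid enolization of C7, gives the dioxolane F3. Stille coupling with 16 gives the dienyne F4, the nickel-catalysed cycloaddition gives the bicyclic ketal F5, and hydrogenation as in step 9 gives F6. Hydrolysis with pyridinium p-toluenesulfonate in wet acetone returns to 21.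

Step 6. The oxygenation of the stannylvinyllithium may be lost to protonation or to loss of tin from the β-stannyl enolate, which would leave no stereodefined silyloxyvinyl partner.

Step 14. Elimination of the activated pseudoaxial alcohol to a diene, or slow displacement next to the tetrasubstituted alkene, may outrun esterification. Fallback: invert by oxidation and reduction and acylate with retention. From 25, Dess–Martin oxidation gives the enone F7. NaBH4/CeCl3·7H2O in MeOH at −78 °C gives the equatorial 3β-alcohol F8. Acylation with the mixed anhydride F9, made from angelic acid 26 and 2,4,6-trichlorobenzoyl chloride (Et3N, toluene, 80 °C; conditions chosen to limit isomerization to the tiglate), returns to 28.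

Further compounds
F1 | step 8 | (2R,5E)-2-(but-2-yn-1-yl)-6-iodo-N-methoxy-N,5-dimethylhex-5-enamide | CC#CC[C@H](C(=O)N(C)OC)CC/C(C)=C/I
F2 | step 8 | (3R,6E)-3-(but-2-yn-1-yl)-7-iodo-6-methylhept-6-en-2-one | CC#CC[C@H](C(C)=O)CC/C(C)=C/I
F3 | step 8 | ethylene ketal of F2, 2-[(5R,8E)-9-iodo-8-methylnon-8-en-2-yn-5-yl]-2-methyl-1,3-dioxolane | CC#CC[C@H](C1(C)OCCO1)CC/C(C)=C/I
F4 | step 8 | ketal analogue of 17, 2-methyl-1,3-dioxolan-2-yl in place of the ester | CC#CC[C@H](C1(C)OCCO1)CC/C(C)=C/C=C/O[Si](C)(C)C(C)(C)C
F5 | step 8 | 3α-(tert-butyldimethylsilyloxy)-12-noreudesma-1,4-dien-11-one ethylene ketal | CC3(OCCO3)[C@@H]1CC[C@@]2(C)C=C[C@@H](O[Si](C)(C)C(C)(C)C)C(C)=C2C1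
F6 | step 8 | 3α-(tert-butyldimethylsilyloxy)-12-noreudesm-4-en-11-one ethylene ketal | CC3(OCCO3)[C@@H]1CC[C@@]2(C)CC[C@@H](O[Si](C)(C)C(C)(C)C)C(C)=C2C1
F7 | step 14 | methyl 3-oxoeudesma-4,11(13)-dien-12-oate | C=C(C(=O)OC)[C@@H]1CC[C@@]2(C)CCC(=O)C(C)=C2C1
F8 | step 14 | methyl 3β-hydroxyeudesma-4,11(13)-dien-12-oate | C=C(C(=O)OC)[C@@H]1CC[C@@]2(C)CC[C@H](O)C(C)=C2C1
F9 | step 14 | (Z)-2-methylbut-2-enoic 2,4,6-trichlorobenzoic anhydride | C/C=C(/C)C(=O)OC(=O)c1c(Cl)cc(Cl)cc1Cl
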